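Substrate that has gone to side product cannot come back as target, since neither step has a reverse, so the target's yield is capped by the first step's share of the substrate's turnover.

| setting | spring | winter | dusk |
|---|---|---|---|
| substrate | 0.18 M | 0.18 M | 0.18 M |
| temperature | 20 °C | 70 °C | 45 °C |
| time | 3.0 h | 3.0 h | 3.0 h |

    substrate → target (k1 = 0.0055 min⁻¹, Ea1 = 101 kJ mol⁻¹)
    substrate → side product (k2 = 6.0 × 10⁻⁴ min⁻¹, Ea2 = 91.0 kJ mol⁻¹)
    (constants at 20 °C)

- which of the two there is more of at the end, spring (target / side product)
- which of the two there is more of at the end, winter (target / side product)
- which of the two there is more of at the end, dusk (target / side product)
- final target, as a percentage of the substrate charged, in spring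
- final target, as a percentage of the substrate charged, in winter
- final target, as a percentage of the substrate charged, in dusk

- at 20 °C the constants are as listed, elsewhere as the activation energies make them

Both steps are first order in substrate. Dividing the rate that makes target by the rate that makes side product therefore removes the substrate concentration and the time, and a ratio of rate constants remains. In dusk that ratio is 12.7, the target made per side product made, or selectivity factor. The first step in dusk therefore takes a share of 92.7%.

My reckoning sets dusk beside a repeat of it at 20 °C, which matches spring in charge, time and temperature. In that cooler flask the factor is 9.17, so its share is lower than dusk's, at 90.2%. Dusk's substrate falls with a summed rate constant of 0.154 min⁻¹, which gives a half-life of 4.50 min, far shorter than the 3.0 h allowed, so dusk's yield is its share. In spring the summed constant is 0.00610 min⁻¹, which leaves 33.4% of the substrate at the end, so spring's yield is 60.1%. Winter's factor is 16.7, and with its turnover taken as complete its yield is 94.3%. Each of these factors stands above one, so I expect target to lead in spring, winter and dusk.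

The forecast also names target in spring, target in winter and target in dusk, with yields of 60.1%, 94.3% and 92.7%. Its ground for the two warm flasks is that “conversion is essentially complete and the yield is simply the selectivity”.

The simulation gives 60.1% target in spring, 94.3% in winter and 92.7% in dusk, with target ahead in each. Dusk holds 92.7% target against 7.32% side product, a ratio of 12.7 beside the factor of 12.7. The neighbour, dusk repeated at 20 °C, has the factor 9.17. Its share of 90.2%, applied to the reckoned 66.6% of substrate turned over, gives 60.1% target. That neighbour ends with 60.1% target, 6.56% side product and 33% of its substrate still there.

The rate constants come from no measurement; the rest is arithmetic.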